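**Strategy.** Both flavan units are traced back to one building block, penta-O-benzyl-epigallocatechin, whose pyran ring C is opened at C3–C4, the bond between the carbinol carbon and the benzylic methylene on phloroglucinol ring A. An iridium-catalysed asymmetric allylic etherification sets C2 in an open-chain aryl 1-arylallyl ether that carries an ortho vinyl group; ring-closing metathesis then forms C3=C4 and closes ring C in one operation. The styrene-type C3=C4 alkene directs hydroboration to C3, and oxidation/L-Selectride reduction gives the 2,3-cis alcohol. C8 bromination, galloylation of one half, C4 activation of the other, 4β→6 coupling and hydrogenolysis finish the synthesis.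

Key step: step 7

Assumption: the (Sa,Sc,Sc) enantiomer of the binaphthol-derived N,N-bis(1-phenylethyl)phosphoramidite is taken to deliver the (S)-configured branched ether 8; if the sense of induction is the opposite, the antipodal ligand is used.

**Route**

Step 1
Reactants: 1 3,5-bis(benzyloxy)phenol
Product: 2 2,4-bis(benzyloxy)-6-hydroxybenzaldehyde
Conditions: MgCl2, Et3N, (CH2O)n, MeCN, reflux
Reagents that add atoms: paraformaldehyde (formaldehyde), C=O
Why: Casnati–Skattebøl ortho-formylation: the magnesium phenoxide delivers formaldehyde only ortho to the free hydroxyl, the two ortho positions of 1 are equivalent, and a second equivalent of formaldehyde oxidises the salicyl alcohol to the aldehyde, so a single regioisomer is expected.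

Step 2
Reactants: 2 2,4-bis(benzyloxy)-6-hydroxybenzaldehyde
Product: 3 3,5-bis(benzyloxy)-2-ethenylphenol
Conditions: Ph3PCH3Br (2.5 equiv), KOt-Bu (2.5 equiv), THF, 0 °C to rt
Reagents that add atoms: methyltriphenylphosphonium bromide, C[P+](c1ccccc1)(c1ccccc1)c1ccccc1.[Br-]
Why: Wittig methylenation with an excess of the unstabilised ylide converts the aldehyde into the styrene while the phenol is carried as its potassium salt and is regenerated on work-up.

Step 3
Reactants: 4 3,4,5-tris(benzyloxy)benzaldehyde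
Product: 5 ethyl (2E)-3-[3,4,5-tris(benzyloxy)phenyl]prop-2-enoate
Conditions: (EtO)2P(O)CH2CO2Et, NaH, THF, 0 °C to rt
Reagents that add atoms: triethyl phosphonoacetate, CCOC(=O)CP(=O)(OCC)OCC
Why: Horner–Wadsworth–Emmons olefination of an aromatic aldehyde with the stabilised phosphonate anion should give the E-cinnamate.

Step 4
Reactants: 5 ethyl (2E)-3-[3,4,5-tris(benzyloxy)phenyl]prop-2-enoate
Product: 6 (2E)-3-[3,4,5-tris(benzyloxy)phenyl]prop-2-en-1-ol
Conditions: i-Bu2AlH (2.2 equiv), CH2Cl2, −78 °C; aqueous work-up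
Reagents that add atoms: none
Why: i-Bu2AlH reduces the conjugated ester by 1,2-addition to the allylic alcohol without touching the alkene or the benzyl ethers.

Step 5
Reactants: 6 (2E)-3-[3,4,5-tris(benzyloxy)phenyl]prop-2-en-1-ol
Product: 7 methyl (2E)-3-[3,4,5-tris(benzyloxy)phenyl]prop-2-en-1-yl carbonate
Conditions: ClCO2Me, pyridine, CH2Cl2, 0 °C
Reagents that add atoms: methyl chloroformate, COC(=O)Cl
Why: O-acylation of the primary allylic alcohol with the chloroformate installs the carbonate leaving group needed for ionisation by iridium.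

Step 6
Reactants: 3 3,5-bis(benzyloxy)-2-ethenylphenol; 7 methyl (2E)-3-[3,4,5-tris(benzyloxy)phenyl]prop-2-en-1-yl carbonate
Product: 8 1,5-bis(benzyloxy)-2-ethenyl-3-{[(1S)-1-[3,4,5-tris(benzyloxy)phenyl]prop-2-en-1-yl]oxy}benzene
Conditions: [Ir(cod)Cl]2 (2 mol %), (Sa,Sc,Sc)-O,O′-(1,1′-binaphthyl-2,2′-diyl) N,N-bis(1-phenylethyl)phosphoramidite (4 mol %, pre-activated with n-PrNH2), K3PO4, THF, 50 °C
Reagents that add atoms: none
Why: Iridium-catalysed asymmetric allylic etherification: the cyclometallated iridium phosphoramidite complex ionises the carbonate and the phenoxide attacks the aryl-bearing allyl terminus, which gives the branched ether and sets the future C2 stereocenter under ligand control, 2-vinylphenoxides being established nucleophiles for this reaction.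

Step 7
Reactants: 8 1,5-bis(benzyloxy)-2-ethenyl-3-{[(1S)-1-[3,4,5-tris(benzyloxy)phenyl]prop-2-en-1-yl]oxy}benzene
Product: 9 (2S)-5,7-bis(benzyloxy)-2-[3,4,5-tris(benzyloxy)phenyl]-2H-chromene
Conditions: (H2IMes)(PCy3)Cl2Ru=CHPh (second-generation Grubbs catalyst, 5 mol %), 1,4-benzoquinone (10 mol %), CH2Cl2 (5 mM), 35 °C, dark
Reagents that add atoms: none
Why: The ruthenium benzylidene exchanges onto one terminal alkene of 8, the resulting alkylidene undergoes intramolecular [2+2] cycloaddition with the other alkene, and the ruthenacyclobutane collapses to the C3=C4 double bond with loss of ethene, which drives the reaction. The closest known reaction type is ring-closing metathesis of 2-vinylaryl allyl ethers to 2H-chromenes, including 2-aryl examples made from iridium-derived branched ethers. Ring C is closed as a six-membered 2H-pyran by olefin metathesis, the new alkene being endocyclic and conjugated with ring A. No stereocenter is formed, and C2 is untouched because no bond to it is broken, so the configuration set in step 6 is carried over (the descriptor stays S only by priority rules). The step needs ring closure to win over intermolecular metathesis and over migration of the allylic double bond, which high dilution, the ortho relationship of the two alkenes and the hydride scavenger 1,4-benzoquinone should secure; mild temperature and exclusion of light guard against electrocyclic opening of the chromene, which would erode C2.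

Step 8
Reactants: 9 (2S)-5,7-bis(benzyloxy)-2-[3,4,5-tris(benzyloxy)phenyl]-2H-chromene
Product: 11 (2R,3S)-5,7-bis(benzyloxy)-2-[3,4,5-tris(benzyloxy)phenyl]chroman-3-ol (2,3-trans), via alkylborane 10 (not isolated)
Conditions: BH3·THF, THF, 0 °C to rt; then NaOH, H2O2, 0 °C
Reagents that add atoms: borane (used as its THF complex), B (boron stays only in intermediate 10); hydrogen peroxide, OO
Why: Hydroboration–oxidation: borane adds syn with boron at C3, away from the electron-rich benzylic C4 and on the face opposite the C2 aryl group, and oxidation with retention gives the 2,3-trans alcohol, whose C3 configuration is corrected in steps 9 and 10.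

Step 9
Reactants: 11 (2R,3S)-5,7-bis(benzyloxy)-2-[3,4,5-tris(benzyloxy)phenyl]chroman-3-ol
Product: 12 (2R)-5,7-bis(benzyloxy)-2-[3,4,5-tris(benzyloxy)phenyl]chroman-3-one
Conditions: Dess–Martin periodinane, wet CH2Cl2, rt
Reagents that add atoms: none
Why: Dess–Martin oxidation converts the secondary alcohol into the ketone under nearly neutral conditions that should leave the C2 stereocenter next to the new carbonyl unepimerised.

Step 10
Reactants: 12 (2R)-5,7-bis(benzyloxy)-2-[3,4,5-tris(benzyloxy)phenyl]chroman-3-one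
Product: 13 (2R,3R)-5,7-bis(benzyloxy)-2-[3,4,5-tris(benzyloxy)phenyl]chroman-3-ol (penta-O-benzyl-epigallocatechin, 2,3-cis)
Conditions: LiBH(s-Bu)3 (L-Selectride), LiBr, THF, −78 °C; aqueous work-up
Reagents that add atoms: none
Why: Diastereoselective ketone reduction known for benzylated flavan-3-ones: the bulky hydride attacks along the equatorial trajectory, anti to the C2 aryl group, so that the C3 hydroxyl ends up axial and cis to the aryl group (3R).

Step 11
Reactants: 13 (2R,3R)-5,7-bis(benzyloxy)-2-[3,4,5-tris(benzyloxy)phenyl]chroman-3-ol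
Product: 14 (2R,3R)-5,7-bis(benzyloxy)-8-bromo-2-[3,4,5-tris(benzyloxy)phenyl]chroman-3-ol
Conditions: N-bromosuccinimide (1.0 equiv), CH2Cl2, −78 °C to rt
Reagents that add atoms: N-bromosuccinimide, O=C1CCC(=O)N1Br
Why: Electrophilic aromatic bromination takes place on the most electron-rich ring A and prefers C8 to C6, which lies between two benzyloxy groups, as is usual for benzylated flavan-3-ols, so that C6 is left as the only free position.

Step 12
Reactants: 14 (2R,3R)-5,7-bis(benzyloxy)-8-bromo-2-[3,4,5-tris(benzyloxy)phenyl]chroman-3-ol (one portion); 15 3,4,5-tris(benzyloxy)benzoic acid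
Product: 16 (2R,3R)-5,7-bis(benzyloxy)-8-bromo-2-[3,4,5-tris(benzyloxy)phenyl]chroman-3-yl 3,4,5-tris(benzyloxy)benzoate
Conditions: DCC, DMAP, CH2Cl2, rt
Reagents that add atoms: none
Why: Steglich esterification acylates the axial C3 hydroxyl through the acylpyridinium ion without affecting any stereocenter.

Step 13
Reactants: 14 (2R,3R)-5,7-bis(benzyloxy)-8-bromo-2-[3,4,5-tris(benzyloxy)phenyl]chroman-3-ol (second portion)
Product: 17 (2R,3R,4S)-5,7-bis(benzyloxy)-8-bromo-4-(2-ethoxyethoxy)-2-[3,4,5-tris(benzyloxy)phenyl]chroman-3-ol (4β-ether, 3,4-trans)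
Conditions: DDQ (2 equiv), 2-ethoxyethanol, CH2Cl2, rt
Reagents that add atoms: 2-ethoxyethanol, CCOCCO
Why: Oxidative benzylic functionalisation: DDQ abstracts hydride from C4 next to the electron-rich ring A and the resulting cation (quinone methide) is trapped by 2-ethoxyethanol on the face trans to the C3 hydroxyl, which sets C4 as 4β.

Step 14
Reactants: 17 the 4β-(2-ethoxyethoxy) electrophile; 16 the 8-bromo gallate nucleophile (3 equiv, excess recovered)
Product: 18 8-bromo-penta-O-benzyl-epigallocatechin-(4β→6)-8-bromo-penta-O-benzyl-epigallocatechin 3-O-[3,4,5-tris(benzyloxy)benzoate]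
Conditions: TMSOTf (cat.), CH2Cl2, −78 to −40 °C; Et3N quench
Reagents that add atoms: none
Why: Lewis acid-promoted Friedel–Crafts-type flavan coupling: TMSOTf ionises the C4 ether of 17 and C6 of 16, the only unsubstituted position of its ring A, attacks the cation trans to the C3 hydroxyl to give the 3,4-trans (4β) interflavan bond, while both C8 bromines block 4→8 bonding and self-condensation through C8.

Step 15
Reactants: 18 the protected dibromo dimer
Product: 19 epigallocatechin-(4β→6)-epigallocatechin 3-O-gallate (target, CNP0204196.2)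
Conditions: H2 (1 atm), Pd(OH)2 on carbon, Et3N (2.2 equiv), degassed THF/MeOH/H2O, rt
Reagents that add atoms: none
Why: Catalytic hydrogenolysis cleaves all thirteen benzyl ethers and, with Et3N as acid scavenger, both aryl C–Br bonds, while the gallate ester, the benzylic C2–O1 bonds and the interflavan bond should be retained as in related deprotections of benzylated proanthocyanidins.

**Compound list**

1 | 3,5-bis(benzyloxy)phenol | Oc1cc(OCc2ccccc2)cc(OCc2ccccc2)c1 | starting material
2 | 2,4-bis(benzyloxy)-6-hydroxybenzaldehyde | O=Cc1c(O)cc(OCc2ccccc2)cc1OCc1ccccc1 | intermediate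
3 | 3,5-bis(benzyloxy)-2-ethenylphenol | C=Cc1c(O)cc(OCc2ccccc2)cc1OCc1ccccc1 | intermediate
4 | 3,4,5-tris(benzyloxy)benzaldehyde | O=Cc1cc(OCc2ccccc2)c(OCc2ccccc2)c(OCc2ccccc2)c1 | starting material
5 | ethyl (2E)-3-[3,4,5-tris(benzyloxy)phenyl]prop-2-enoate | CCOC(=O)/C=C/c1cc(OCc2ccccc2)c(OCc2ccccc2)c(OCc2ccccc2)c1 | intermediate
6 | (2E)-3-[3,4,5-tris(benzyloxy)phenyl]prop-2-en-1-ol | OC/C=C/c1cc(OCc2ccccc2)c(OCc2ccccc2)c(OCc2ccccc2)c1 | intermediate
7 | methyl (2E)-3-[3,4,5-tris(benzyloxy)phenyl]prop-2-en-1-yl carbonate | COC(=O)OC/C=C/c1cc(OCc2ccccc2)c(OCc2ccccc2)c(OCc2ccccc2)c1 | intermediate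
8 | 1,5-bis(benzyloxy)-2-ethenyl-3-{[(1S)-1-[3,4,5-tris(benzyloxy)phenyl]prop-2-en-1-yl]oxy}benzene | C=C[C@H](Oc1cc(OCc2ccccc2)cc(OCc2ccccc2)c1C=C)c1cc(OCc2ccccc2)c(OCc2ccccc2)c(OCc2ccccc2)c1 | intermediate
9 | (2S)-5,7-bis(benzyloxy)-2-[3,4,5-tris(benzyloxy)phenyl]-2H-chromene | C1=Cc2c(OCc3ccccc3)cc(OCc3ccccc3)cc2O[C@@H]1c1cc(OCc2ccccc2)c(OCc2ccccc2)c(OCc2ccccc2)c1 | intermediate
10 | C3 alkylborane of 9, boron at C3 trans to the C2 aryl group (drawn as the monoalkylborane) | B[C@H]1Cc2c(OCc3ccccc3)cc(OCc3ccccc3)cc2O[C@@H]1c1cc(OCc2ccccc2)c(OCc2ccccc2)c(OCc2ccccc2)c1 | intermediate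
11 | (2R,3S)-5,7-bis(benzyloxy)-2-[3,4,5-tris(benzyloxy)phenyl]chroman-3-ol (penta-O-benzyl-gallocatechin, 2,3-trans) | O[C@H]1Cc2c(OCc3ccccc3)cc(OCc3ccccc3)cc2O[C@@H]1c1cc(OCc2ccccc2)c(OCc2ccccc2)c(OCc2ccccc2)c1 | intermediate
12 | (2R)-5,7-bis(benzyloxy)-2-[3,4,5-tris(benzyloxy)phenyl]chroman-3-one | O=C1Cc2c(OCc3ccccc3)cc(OCc3ccccc3)cc2O[C@@H]1c1cc(OCc2ccccc2)c(OCc2ccccc2)c(OCc2ccccc2)c1 | intermediate
13 | (2R,3R)-5,7-bis(benzyloxy)-2-[3,4,5-tris(benzyloxy)phenyl]chroman-3-ol (penta-O-benzyl-epigallocatechin, 2,3-cis) | O[C@@H]1Cc2c(OCc3ccccc3)cc(OCc3ccccc3)cc2O[C@@H]1c1cc(OCc2ccccc2)c(OCc2ccccc2)c(OCc2ccccc2)c1 | intermediate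
14 | (2R,3R)-5,7-bis(benzyloxy)-8-bromo-2-[3,4,5-tris(benzyloxy)phenyl]chroman-3-ol | O[C@@H]1Cc2c(OCc3ccccc3)cc(OCc3ccccc3)c(Br)c2O[C@@H]1c1cc(OCc2ccccc2)c(OCc2ccccc2)c(OCc2ccccc2)c1 | intermediate
15 | 3,4,5-tris(benzyloxy)benzoic acid | OC(=O)c1cc(OCc2ccccc2)c(OCc2ccccc2)c(OCc2ccccc2)c1 | starting material
16 | (2R,3R)-5,7-bis(benzyloxy)-8-bromo-2-[3,4,5-tris(benzyloxy)phenyl]chroman-3-yl 3,4,5-tris(benzyloxy)benzoate | O=C(O[C@@H]1Cc2c(OCc3ccccc3)cc(OCc3ccccc3)c(Br)c2O[C@@H]1c1cc(OCc2ccccc2)c(OCc2ccccc2)c(OCc2ccccc2)c1)c1cc(OCc2ccccc2)c(OCc2ccccc2)c(OCc2ccccc2)c1 | intermediate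
17 | (2R,3R,4S)-5,7-bis(benzyloxy)-8-bromo-4-(2-ethoxyethoxy)-2-[3,4,5-tris(benzyloxy)phenyl]chroman-3-ol (4β-ether) | CCOCCO[C@H]1c2c(OCc3ccccc3)cc(OCc3ccccc3)c(Br)c2O[C@H](c2cc(OCc3ccccc3)c(OCc3ccccc3)c(OCc3ccccc3)c2)[C@@H]1O | intermediate
18 | 8-bromo-penta-O-benzyl-epigallocatechin-(4β→6)-8-bromo-penta-O-benzyl-epigallocatechin 3-O-[3,4,5-tris(benzyloxy)benzoate] (both units 2,3-cis, upper unit 3,4-trans) | O=C(O[C@@H]1Cc2c(OCc3ccccc3)c([C@H]3c4c(OCc5ccccc5)cc(OCc5ccccc5)c(Br)c4O[C@H](c4cc(OCc5ccccc5)c(OCc5ccccc5)c(OCc5ccccc5)c4)[C@@H]3O)c(OCc3ccccc3)c(Br)c2O[C@@H]1c1cc(OCc2ccccc2)c(OCc2ccccc2)c(OCc2ccccc2)c1)c1cc(OCc2ccccc2)c(OCc2ccccc2)c(OCc2ccccc2)c1 | intermediate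
19 | epigallocatechin-(4β→6)-epigallocatechin 3-O-gallate | O=C(O[C@@H]1Cc2c(cc(O)c([C@H]3c4c(O)cc(O)cc4O[C@H](c4cc(O)c(O)c(O)c4)[C@@H]3O)c2O)O[C@@H]1c1cc(O)c(O)c(O)c1)c1cc(O)c(O)c(O)c1 | target

**Step count and risks**

Total step count: 15. Longest linear sequence: 12 steps (steps 3, 4, 5, 6, 7, 8, 9, 10, 11, 12 or 13, 14, 15).

The three steps most likely to fail:

Step 6. The electron-rich 1-arylallyl system may ionise again after the ether is formed, so that the branched ether drifts to the linear isomer or loses enantiopurity, and the ortho-substituted phenoxide may attack too slowly. Fallback, setting out from 4 and 3: catalytic asymmetric addition of Zn(CH=CH2)2 to aldehyde 4 in the presence of a chiral amino alcohol ligand (toluene, 0 °C) gives (1R)-1-[3,4,5-tris(benzyloxy)phenyl]prop-2-en-1-ol F1, which is joined to phenol 3 by a Mitsunobu etherification (PPh3, diisopropyl azodicarboxylate, toluene, −20 °C) with inversion at the carbinol carbon. The route is rejoined at 8.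

Step 7. The ruthenium alkylidene may be held back as a chelate by the ortho-alkoxy styrene, ruthenium hydrides may shift the allylic double bond into an enol ether, or the chromene may lose C2 integrity by electrocyclic ring opening. Fallback, setting out from 2 and 7: the iridium etherification of step 6 is run on the salicylaldehyde to give 2,4-bis(benzyloxy)-6-{[(1S)-1-[3,4,5-tris(benzyloxy)phenyl]prop-2-en-1-yl]oxy}benzaldehyde F2. Ring C is then closed by stoichiometric olefin metathesis/carbonyl olefination with Mo(=CHCMe2Ph)(=N-2,6-i-Pr2C6H3)[OCMe(CF3)2]2 (benzene, rt), a reaction type known for olefinic ketones and esters. The molybdenum alkylidene formed at the terminal alkene olefinates the aldehyde intramolecularly and forms the same C3=C4 bond. The route is rejoined at 9.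

Step 14. Attack by the hindered, bromine-deactivated C6 may be slow, the electrophile may condense with itself or with the product through their own free C6 positions, and the acid may scramble the new interflavan bond. Fallback, setting out from 17: exchange of the 2-ethoxyethoxy group with 2-mercaptobenzothiazole (BF3·OEt2, CH2Cl2, 0 °C) gives (2R,3S,4S)-4-(1,3-benzothiazol-2-ylsulfanyl)-5,7-bis(benzyloxy)-8-bromo-2-[3,4,5-tris(benzyloxy)phenyl]chroman-3-ol F3 (4β-thioether). F3 is activated by the thiophilic salt AgBF4 (THF, 0 °C) in the presence of 16 under non-acidic conditions. The route is rejoined at 18.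

Further compounds
F1 | step 6 | (1R)-1-[3,4,5-tris(benzyloxy)phenyl]prop-2-en-1-ol | C=C[C@@H](O)c1cc(OCc2ccccc2)c(OCc2ccccc2)c(OCc2ccccc2)c1
F2 | step 7 | 2,4-bis(benzyloxy)-6-{[(1S)-1-[3,4,5-tris(benzyloxy)phenyl]prop-2-en-1-yl]oxy}benzaldehyde | C=C[C@H](Oc1cc(OCc2ccccc2)cc(OCc2ccccc2)c1C=O)c1cc(OCc2ccccc2)c(OCc2ccccc2)c(OCc2ccccc2)c1
F3 | step 14 | (2R,3S,4S)-4-(1,3-benzothiazol-2-ylsulfanyl)-5,7-bis(benzyloxy)-8-bromo-2-[3,4,5-tris(benzyloxy)phenyl]chroman-3-ol | c1ccc2sc(S[C@H]3c4c(OCc5ccccc5)cc(OCc5ccccc5)c(Br)c4O[C@H](c4cc(OCc5ccccc5)c(OCc5ccccc5)c(OCc5ccccc5)c4)[C@@H]3O)nc2c1
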